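The earlier runs and the new flask were computed from invented constants; the scatter is artificial.

**Minutes of the meeting on the four flasks**

It was decided to argue from one slope of the cedar run, and to settle what that slope means before any number was offered for the new flasks.

| flask | solid substrate | second substrate | enzyme | remark | time |
|---|---|---|---|---|---|
| cedar | 0.075 M | 2.5 equiv | 0.01 mol% | run made earlier |  |
| ochre | 0.050 M | 7.50 equiv | 0.01 mol% |  | 4.0 d |
| teal | 0.050 M | 1.70 equiv | 0.01 mol% |  | 4.0 d |
| blue | 0.050 M | 0.620 equiv | 0.01 mol% |  | 4.0 d |
| red | 0.050 M | 2.50 equiv | 0.01 mol% |  | 4.0 d |

- cedar (time / d: product / %): 0.625: 5.5; 1.25: 11.5; 1.67: 15.4; 2.50: 23.3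

(standard deviation of a reading: 0.5 percentage points)

- given per volume of solution although it is solid: solid substrate
- the analysis behind the earlier runs scatters by 0.5 percentage points, standard deviation
- at the start none of the solid substrate is in solution
- what has only dissolved of solid substrate counts as not reacted
- no earlier run changes the charge of enzyme; that part of a forecast is a guess

* the flasks put in order of amount of product, in percent of the solid substrate charged, best first, at 4.0 d (ochre / teal / blue / red)
* the amount of product, in percent of the solid substrate charged of the flask you put first, at 4.0 d
* the amount of product, in percent of the solid substrate charged of the flask you put last, at 4.0 d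

Nobody disputed the reading: cedar's product climbs almost in a straight line, by 0.0949 d⁻¹ of the charge per day between its first and last readings.

I argued that none of the solid substrate is in solution at the start, so whatever reacts has first dissolved. If the enzyme takes up dissolved material as it arrives, the solution stays lean and steady, and dissolving is the rate-limiting step. The quantity to carry is then the feed, cedar's slope times cedar's charge of solid substrate, 0.00712 M d⁻¹. On this reading the feed is constant, so integrating it gives the fraction reacted as feed times time divided by the charge.

At 0.050 M the daily share becomes 0.142 d⁻¹, larger than cedar's, and 4.0 d gives 57.0% of the charge. I committed to that figure for ochre, placed first. I placed blue last, as the flask with the smallest charge of second substrate, 0.620 equiv, and gave it no figure of its own.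

The forecaster disagreed, holding that “Enzyme is charged in proportion to solid, so percent per day should not change with loading”. The forecast reads ochre > red > teal > blue, with 38% on top and 28% at the bottom. Cedar, a single run, could not choose between us.

**Result**

    starting material + enzyme ⇌ starting complex (K = 203 L mol⁻¹, k = 1140 L mol⁻¹ s⁻¹)
    second substrate + starting complex ⇌ ternary complex (K = 9.70 L mol⁻¹, k = 380 L mol⁻¹ s⁻¹)
    ternary complex → enzyme + product (k = 0.226 s⁻¹)
    solid substrate ⇌ starting material, rate k4*(cs4 - [starting material]) while solid is left; crystals form when [starting material] > cs4 (solubility = 6.80 mM, k = 1.19 × 10⁻⁵ s⁻¹)

The order came out as ochre > red > teal > blue, with ochre at 54.7% of its charge against the reckoned 57.0%, and blue last at 36.8%. In ochre, dissolved starting material stood at 0.249% of the charge after 2.00 d and 0.258% after 4.00 d. Ochre's product over its time corresponds to a feed of 0.00683 M d⁻¹, beside the 0.00712 M d⁻¹ read from cedar. A neighbour of ochre, with its enzyme cut to a quarter at 0.0025 mol%, still reached 49.6% of its charge, which corresponds to a feed of 0.00620 M d⁻¹.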